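**Plan**

1. The last cut is the benzylic O–Si bond. The key cut opens ring A (C1 ester, C2 aryloxy, C3 H, C4 methyl, C5 prenyl, C6 OH) at C4–C5 and C6–C1. This gives a 4-aryloxy-6-methyl-2-pyrone-3-carboxylate (C1–C4) and the bis-silyl ketene acetal of 5-methylhex-4-enoic acid (C5, C6 and the phenol oxygen).
2. Earlier cuts: the diaryl ether C–O bond at pyrone C4 (tosylate plus ring B phenoxide), and the pyrone itself (dimethyl malonate plus acetylketene).
3. Forward order: ring B phenol in three steps; pyrone ring by acylation and lactonisation; ether union at C4; ring A by [4+2] addition, loss of CO2 and loss of silanol; desilylation.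
4. Enabling feature: ring A is a salicylate. Its C6 hydroxyl is ortho to the C1 ester, and C1–C4 form an unbroken ester/aryloxy/H/methyl run. That is the imprint of pyrone C3–C6 joined to the carboxyl and α-carbons of a carboxylic acid.
5. Stereochemistry: the target has no stereocentre and its alkene carries two identical methyl groups, so nothing needs control. The sp3 centres of the cycloadduct vanish on aromatisation.

Key step: step 8

Assumption: 5-methylhex-4-enoic acid is taken as purchasable; otherwise it is a Johnson–Claisen rearrangement and a saponification away from 2-methylbut-3-en-2-ol.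

Throughout, Ar = 2-{[(tert-butyldimethylsilyl)oxy]methyl}-4,6-dimethoxyphenyl.

**Route**

Step 1
Reactants: 1 5-bromo-2-hydroxy-3-methoxybenzaldehyde
Product: 2 2-hydroxy-3,5-dimethoxybenzaldehyde
Conditions: NaOMe (5 equiv), CuBr (0.2 equiv), EtOAc (0.2 equiv), MeOH/DMF, 110 °C; then 1 M HCl
Reagents that add atoms: sodium methoxide, [Na+].[O-]C
Why: Copper-catalysed Ullmann-type methanolysis of the aryl bromide, the exchange that turns bromovanillin into syringaldehyde, should replace bromine by methoxy while the aldehyde is shielded from methoxide as its ortho-phenoxide.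

Step 2
Reactants: 2 2-hydroxy-3,5-dimethoxybenzaldehyde
Product: 3 2-(hydroxymethyl)-4,6-dimethoxyphenol
Conditions: NaBH4, MeOH, 0 °C
Reagents that add atoms: none
Why: Borohydride reduction of an aromatic aldehyde to the benzylic alcohol is routine and leaves the aryl methyl ethers untouched.

Step 3
Reactants: 3 2-(hydroxymethyl)-4,6-dimethoxyphenol
Product: 4 2-{[(tert-butyldimethylsilyl)oxy]methyl}-4,6-dimethoxyphenol
Conditions: t-BuMe2SiCl (1.05 equiv), imidazole (2 equiv), CH2Cl2, 0 °C
Reagents that add atoms: tert-butyldimethylsilyl chloride, CC(C)(C)[Si](C)(C)Cl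
Why: Chemoselective silylation is expected because the primary benzylic hydroxyl is far more accessible than the hydrogen-bonded phenol flanked by two ortho substituents, and any aryl silyl ether formed would be lost first on aqueous work-up.

Step 4
Reactants: 5 dimethyl malonate; 6 2,2,6-trimethyl-4H-1,3-dioxin-4-one
Product: 10 methyl 4-hydroxy-6-methyl-2-oxo-2H-pyran-3-carboxylate, via sodium dimethyl malonate 7 (not isolated), via acetylketene 8 (not isolated), via dimethyl 2-(3-oxobutanoyl)malonate 9 (not isolated)
Conditions: NaH, THF, 0 °C; then 6, toluene, 110 °C, THF and acetone distilled off; then 1 M HCl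
Reagents that add atoms: none
Why: Retro-[4+2] fragmentation of the dioxinone releases acetylketene, which C-acylates the malonate anion, and the enol oxygen of the new acetoacetyl ketone then lactonises onto one ester with loss of methoxide, as in the classical pyrone synthesis from diketene and malonate.

Step 5
Reactants: 10 methyl 4-hydroxy-6-methyl-2-oxo-2H-pyran-3-carboxylate
Product: 11 methyl 6-methyl-2-oxo-4-(tosyloxy)-2H-pyran-3-carboxylate
Conditions: TsCl, Et3N, DMAP (cat.), CH2Cl2, 0 °C
Reagents that add atoms: 4-methylbenzenesulfonyl chloride, Cc1ccc(cc1)S(=O)(=O)Cl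
Why: O-sulfonylation of the acidic 4-hydroxyl, a vinylogous carboxylic acid, is the standard way to make a 4-hydroxy-2-pyrone electrophilic at C4.

Step 6
Reactants: 4 2-{[(tert-butyldimethylsilyl)oxy]methyl}-4,6-dimethoxyphenol; 11 methyl 6-methyl-2-oxo-4-(tosyloxy)-2H-pyran-3-carboxylate
Product: 12 methyl 4-(2-{[(tert-butyldimethylsilyl)oxy]methyl}-4,6-dimethoxyphenoxy)-6-methyl-2-oxo-2H-pyran-3-carboxylate
Conditions: Cs2CO3, MeCN, 0 °C to rt
Reagents that add atoms: none
Why: Addition–elimination (vinylogous nucleophilic acyl substitution) at pyrone C4, which is β to both the lactone carbonyl and the C3 ester, should let even the di-ortho-substituted phenoxide add and expel tosylate.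

Step 7
Reactants: 13 5-methylhex-4-enoic acid
Product: 15 1,1-bis(trimethylsilyloxy)-5-methylhexa-1,4-diene, via dilithium enediolate 14 (not isolated)
Conditions: LiN(iPr)2 (2.2 equiv), THF, −78 to 0 °C; then Me3SiCl (2.5 equiv), −78 °C to rt; filtration under argon, bulb-to-bulb distillation
Reagents that add atoms: chlorotrimethylsilane, C[Si](C)(C)Cl
Why: Double deprotonation of the acid gives the enediolate, which the hard silyl chloride traps on both oxygens (bis-silyl ketene acetal formation from a carboxylic acid dianion), the trisubstituted alkene being inert to the amide base.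

Step 8
Reactants: 12 methyl 4-(2-{[(tert-butyldimethylsilyl)oxy]methyl}-4,6-dimethoxyphenoxy)-6-methyl-2-oxo-2H-pyran-3-carboxylate; 15 1,1-bis(trimethylsilyloxy)-5-methylhexa-1,4-diene
Product: 19 methyl 2-(2-{[(tert-butyldimethylsilyl)oxy]methyl}-4,6-dimethoxyphenoxy)-6-hydroxy-4-methyl-5-(3-methylbut-2-en-1-yl)benzoate, via bridged lactone cycloadduct 16 (not isolated), via bis-silyloxy cyclohexadiene 17 (not isolated), via aryl trimethylsilyl ether 18 (not isolated)
Conditions: 15 (3 equiv), toluene, 120 °C, sealed tube; then MeOH, K2CO3 (cat.), 0 °C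
Reagents that add atoms: none
Why: Pyrone 12 is an electron-poor diene (C3=C4–C5=C6, lowered by the lactone and the C3 ester) and 15 an electron-rich alkene, so an inverse-electron-demand, strongly asynchronous [4+2] is expected in which C2 of 15 (the former α-carbon of the acid) bonds first to the methyl-bearing pyrone C6 and the acetal carbon then closes onto C3 to give bridged lactone 16. Retro-[4+2] loss of carbon dioxide from 16 gives diene 17, 1,2-elimination of trimethylsilanol (H from the prenyl-bearing carbon, silyloxy from the former acetal carbon) aromatises ring A to 18, and methanolysis of the aryl O–Si bond leaves the free salicylate hydroxyl of 19. The closest known reaction is the cycloaddition of 3-carbomethoxy-2-pyrones with 1,1-dialkoxyalkenes, which gives salicylate ethers after loss of carbon dioxide and alcohol; two silyloxy groups are used here so that whichever one leaves, the oxygen that stays is a hydrolysable silyl ether and not a methyl ether. Ring A closes as a six-membered carbocycle by intermolecular cycloaddition (both new bonds, C4–C5 and C6–C1 in ring A numbering, form in this step) and is then aromatised, so the sp3 centres of 16 are erased and no stereocentre has to be controlled. The step needs regioselectivity (acetal carbon to the ester-bearing C3) and site selectivity for C6 over the aryloxy-bearing C4: the first should follow from matched polarisation (largest pyrone LUMO coefficient at C6, largest ketene acetal HOMO coefficient at C2), the second from C4 not being a diene terminus and being deactivated by its own oxygen donor. The isolated prenyl alkene is too electron-neutral to compete as a dienophile.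

Step 9
Reactants: 19 methyl 2-(2-{[(tert-butyldimethylsilyl)oxy]methyl}-4,6-dimethoxyphenoxy)-6-hydroxy-4-methyl-5-(3-methylbut-2-en-1-yl)benzoate
Product: 20 methyl 6-hydroxy-2-[2-(hydroxymethyl)-4,6-dimethoxyphenoxy]-4-methyl-5-(3-methylbut-2-en-1-yl)benzoate (CNP0583011.0)
Conditions: Bu4NF (1.2 equiv), AcOH (1.2 equiv), THF, 0 °C to rt
Reagents that add atoms: none
Why: Fluoride-induced Si–O cleavage, driven by the strong Si–F bond, should free the benzylic alcohol, and the acetic acid buffer keeps the salicylate and the methyl ester safe from basic fluoride.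

**Compound list**

1 | 5-bromo-2-hydroxy-3-methoxybenzaldehyde | COc1cc(Br)cc(C=O)c1O | starting material
2 | 2-hydroxy-3,5-dimethoxybenzaldehyde | COc1cc(OC)cc(C=O)c1O | intermediate
3 | 2-(hydroxymethyl)-4,6-dimethoxyphenol | COc1cc(OC)cc(CO)c1O | intermediate
4 | 2-{[(tert-butyldimethylsilyl)oxy]methyl}-4,6-dimethoxyphenol | COc1cc(OC)cc(CO[Si](C)(C)C(C)(C)C)c1O | intermediate
5 | dimethyl malonate | COC(=O)CC(=O)OC | starting material
6 | 2,2,6-trimethyl-4H-1,3-dioxin-4-one | CC1=CC(=O)OC(C)(C)O1 | starting material
7 | sodium dimethyl malonate | [Na+].COC(=O)[CH-]C(=O)OC | intermediate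
8 | acetylketene (3-oxobut-1-en-1-one) | CC(=O)C=C=O | intermediate
9 | dimethyl 2-(3-oxobutanoyl)malonate (present as its sodium enolate) | CC(=O)CC(=O)C(C(=O)OC)C(=O)OC | intermediate
10 | methyl 4-hydroxy-6-methyl-2-oxo-2H-pyran-3-carboxylate | COC(=O)C1=C(O)C=C(C)OC1=O | intermediate
11 | methyl 6-methyl-2-oxo-4-(tosyloxy)-2H-pyran-3-carboxylate | COC(=O)C1=C(OS(=O)(=O)c2ccc(C)cc2)C=C(C)OC1=O | intermediate
12 | methyl 4-(ArO)-6-methyl-2-oxo-2H-pyran-3-carboxylate | COC(=O)C1=C(Oc2c(CO[Si](C)(C)C(C)(C)C)cc(OC)cc2OC)C=C(C)OC1=O | intermediate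
13 | 5-methylhex-4-enoic acid | CC(C)=CCCC(=O)O | starting material
14 | dilithium 5-methylhexa-1,4-diene-1,1-diolate | [Li+].[Li+].CC(C)=CCC=C([O-])[O-] | intermediate
15 | 1,1-bis(trimethylsilyloxy)-5-methylhexa-1,4-diene | CC(C)=CCC=C(O[Si](C)(C)C)O[Si](C)(C)C | intermediate
16 | methyl 5-(ArO)-1-methyl-7-(3-methylbut-2-en-1-yl)-3-oxo-8,8-bis(trimethylsilyloxy)-2-oxabicyclo[2.2.2]oct-5-ene-4-carboxylate (diastereomer mixture, configuration irrelevant) | COC(=O)C12C(=O)OC(C)(C=C1Oc3c(CO[Si](C)(C)C(C)(C)C)cc(OC)cc3OC)C(CC=C(C)C)C2(O[Si](C)(C)C)O[Si](C)(C)C | intermediate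
17 | methyl 2-(ArO)-4-methyl-5-(3-methylbut-2-en-1-yl)-6,6-bis(trimethylsilyloxy)cyclohexa-1,3-diene-1-carboxylate | COC(=O)C1=C(Oc2c(CO[Si](C)(C)C(C)(C)C)cc(OC)cc2OC)C=C(C)C(CC=C(C)C)C1(O[Si](C)(C)C)O[Si](C)(C)C | intermediate
18 | methyl 2-(ArO)-4-methyl-5-(3-methylbut-2-en-1-yl)-6-(trimethylsilyloxy)benzoate | COC(=O)c1c(Oc2c(CO[Si](C)(C)C(C)(C)C)cc(OC)cc2OC)cc(C)c(CC=C(C)C)c1O[Si](C)(C)C | intermediate
19 | methyl 2-(ArO)-6-hydroxy-4-methyl-5-(3-methylbut-2-en-1-yl)benzoate | COC(=O)c1c(Oc2c(CO[Si](C)(C)C(C)(C)C)cc(OC)cc2OC)cc(C)c(CC=C(C)C)c1O | intermediate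
20 | methyl 6-hydroxy-2-[2-(hydroxymethyl)-4,6-dimethoxyphenoxy]-4-methyl-5-(3-methylbut-2-en-1-yl)benzoate | COC(=O)c1c(Oc2c(CO)cc(OC)cc2OC)cc(C)c(CC=C(C)C)c1O | target

**Count**

Total steps: 9. Longest linear sequence: 6 steps (steps 1, 2, 3, 6, 8, 9; compounds 1 → 2 → 3 → 4 → 12 → 19 → 20).

**Steps most likely to fail**

Step 8. The β-substituted, moisture-sensitive ketene acetal may add too slowly to the methyl-bearing diene terminus. It may also stop at an open Michael adduct after silyl transfer, or attack C4 with expulsion of the aryloxide. The fallback sets out from pyrone 12 and uses commercial, unhindered 1,1-dimethoxyethene (toluene, 120–140 °C), the standard partner for this cycloaddition. Through bridged lactone F1 and dimethoxycyclohexadiene F2 this should give the anisole ester methyl 2-(ArO)-6-methoxy-4-methylbenzoate F3. BCl3 (CH2Cl2, −78 °C, where the primary silyl ether is expected to hold) would then cleave only the methoxy group chelated to the ester, giving phenol F4. Pd(PPh3)4-catalysed O-alkylation with methyl 2-methylbut-3-en-2-yl carbonate (THF, 0 °C) would give the tertiary allyl ether F5. An aromatic Claisen rearrangement (toluene, 110 °C) would carry the allyl unit, inverted to a prenyl group, to the only free ortho carbon via dienone F6, and the sequence comes back to the route at 19.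

Step 6. The hindered phenoxide may attack sulfur (sulfonyl transfer) or the lactone carbonyl instead of C4. The ortho-silyloxymethyl phenoxide may also suffer silyl migration. The fallback sets out from hydroxypyrone 10. Oxalyl chloride with catalytic DMF (CH2Cl2, 0 °C) would convert it into the vinylogous acid chloride methyl 4-chloro-6-methyl-2-oxo-2H-pyran-3-carboxylate F7. This is a smaller electrophile that offers the nucleophile carbon only. Reaction of F7 with phenol 4 (Cs2CO3, MeCN, 0 °C) comes back to the route at 12.

Step 4. The thermally generated acetylketene may dimerise or O-acylate faster than it C-acylates the poorly soluble sodium malonate. The tricarbonyl may also fail to lactonise under basic conditions. The fallback sets out from dimethyl malonate 5 and replaces the ketene by a masked acetoacetyl chloride. Soft enolisation (MgCl2, Et3N, MeCN, 0 °C) and C-acylation with (E)-3-methoxybut-2-enoyl chloride F8 (from the commercial acid and oxalyl chloride) would give dimethyl 2-[(E)-3-methoxybut-2-enoyl]malonate F9. Aqueous acid (2 M HCl, THF, 50 °C) would unmask the ketone to 9 and close the lactone, coming back to the route at 10.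

**Further compounds**

F1 | step 8 | methyl 5-(ArO)-8,8-dimethoxy-1-methyl-3-oxo-2-oxabicyclo[2.2.2]oct-5-ene-4-carboxylate | COC(=O)C12C(=O)OC(C)(C=C1Oc3c(CO[Si](C)(C)C(C)(C)C)cc(OC)cc3OC)CC2(OC)OC
F2 | step 8 | methyl 2-(ArO)-6,6-dimethoxy-4-methylcyclohexa-1,3-diene-1-carboxylate | COC(=O)C1=C(Oc2c(CO[Si](C)(C)C(C)(C)C)cc(OC)cc2OC)C=C(C)CC1(OC)OC
F3 | step 8 | methyl 2-(ArO)-6-methoxy-4-methylbenzoate | COC(=O)c1c(Oc2c(CO[Si](C)(C)C(C)(C)C)cc(OC)cc2OC)cc(C)cc1OC
F4 | step 8 | methyl 2-(ArO)-6-hydroxy-4-methylbenzoate | COC(=O)c1c(Oc2c(CO[Si](C)(C)C(C)(C)C)cc(OC)cc2OC)cc(C)cc1O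
F5 | step 8 | methyl 2-(ArO)-4-methyl-6-[(2-methylbut-3-en-2-yl)oxy]benzoate | COC(=O)c1c(Oc2c(CO[Si](C)(C)C(C)(C)C)cc(OC)cc2OC)cc(C)cc1OC(C)(C)C=C
F6 | step 8 | methyl 2-(ArO)-4-methyl-5-(3-methylbut-2-en-1-yl)-6-oxocyclohexa-1,3-diene-1-carboxylate | COC(=O)C1=C(Oc2c(CO[Si](C)(C)C(C)(C)C)cc(OC)cc2OC)C=C(C)C(CC=C(C)C)C1=O
F7 | step 6 | methyl 4-chloro-6-methyl-2-oxo-2H-pyran-3-carboxylate | COC(=O)C1=C(Cl)C=C(C)OC1=O
F8 | step 4 | (E)-3-methoxybut-2-enoyl chloride | CO/C(C)=C/C(=O)Cl
F9 | step 4 | dimethyl 2-[(E)-3-methoxybut-2-enoyl]malonate | CO/C(C)=C/C(=O)C(C(=O)OC)C(=O)OC
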